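**Retrosynthetic overview**
1. Pyran ring last: the chromene C2–O bond is closed by chiral-acid cyclodehydration of an o-hydroxystyryl tertiary allylic alcohol, built from the C6-methyl enone by vinylogous aldol with methyl vinyl ketone and a Heck arylation.
2. Cyclohexenone ring: aldol condensation of a 1,5-diketone whose γ-hydroxy-ketone arm is made in the same flask by the key bond, an acetone-derived ketyl radical (carbonyl carbon acting as nucleophile) adding to the β-carbon of a vinyl ketone.
3. Cyclopentane first: amine-catalysed 5-exo Michael cyclisation of an α-branched aldehyde onto a β,β-disubstituted enone sets both quaternary carbons (methyls trans).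
4. Acyclic chain: B-alkyl Suzuki coupling of 2-methylpent-4-en-1-ol with the enol triflate of acetylacetone.
5. Ring order: cyclopentane → cyclohexenone → pyran; no protecting groups.

Assumption: the SMILES is read as 2S at the chromene and 3aS,7aR (trans-fused, angular methyls anti) in the hydrindenone; where a catalyst antipode is not named, it is the one that gives the stated descriptor.

**Step 1**
Reactants: 1 pentane-2,4-dione
Product: 2 (E)-4-oxopent-2-en-2-yl trifluoromethanesulfonate
Conditions: Tf2O, aq. Me4NOH, hexane, 0–5 °C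
Reagents that add atoms: trifluoromethanesulfonic anhydride, O=S(=O)(OS(=O)(=O)C(F)(F)F)C(F)(F)F
Why: Biphasic enol triflation of the 1,3-diketone (O-sulfonylation of the non-chelated tetramethylammonium enolate) gives the E-configured vinylogous acyl triflate.

**Step 2**
Reactants: 3 2-methylpent-4-en-1-ol (racemic), 2 (E)-4-oxopent-2-en-2-yl trifluoromethanesulfonate
Product: 5 (3E)-9-hydroxy-4,8-dimethylnon-3-en-2-one, via alkylborane 4 (not isolated)
Conditions: 9-BBN (2.1 equiv), THF, 0 °C→rt; then 2, PdCl2(dppf) (3 mol%), 3 M aq. K3PO4, DMF, rt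
Reagents that add atoms: none
Why: Anti-Markovnikov hydroboration of the terminal alkene then B-alkyl Suzuki–Miyaura coupling with the activated enol triflate joins the chains with retention of the E geometry, the second equivalent of 9-BBN only tying up the hydroxyl as a borinate that is cleaved on work-up.

**Step 3**
Reactants: 5 (3E)-9-hydroxy-4,8-dimethylnon-3-en-2-one
Product: 6 (6E)-2,6-dimethyl-8-oxonon-6-enal (racemic)
Conditions: Dess–Martin periodinane, CH2Cl2, 0 °C→rt
Reagents that add atoms: none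
Why: Dess–Martin oxidation takes the primary alcohol to the aldehyde without touching the enone, and the racemic α-centre is planarised in the next step.

**Step 4**
Reactants: 6 (6E)-2,6-dimethyl-8-oxonon-6-enal
Product: 7 (1S,2R)-1,2-dimethyl-2-(2-oxopropyl)cyclopentane-1-carbaldehyde
Conditions: chiral primary amine–thiourea catalyst (20 mol%), PhCO2H (20 mol%), toluene, 4 °C, stopped at full conversion
Reagents that add atoms: none
Why: Proposed new method: the catalyst's primary amine turns the aldehyde into its tetrasubstituted enamine while the thiourea hydrogen-bonds the enone, and 5-exo-trig Michael addition through an open transition state with the two π-systems antiperiplanar puts the formyl and 2-oxopropyl arms trans (methyls trans) on the catalyst-dictated face to give 1S,2R; the closest known reactions are aminocatalytic intramolecular Michael cyclisations of formyl enones and primary-amine–thiourea Michael additions of α,α-disubstituted aldehydes.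

**Step 5**
Reactants: 7 (1S,2R)-1,2-dimethyl-2-(2-oxopropyl)cyclopentane-1-carbaldehyde, 8 vinyl bromide
Product: 9 1-[(1S,2R)-1,2-dimethyl-2-(2-oxopropyl)cyclopentyl]prop-2-en-1-ol (both carbinol epimers)
Conditions: CrCl2 (4 equiv), NiCl2 (1 mol%), DMF, rt
Reagents that add atoms: none
Why: Nozaki–Hiyama–Kishi vinylation adds the vinylchromium species to the hindered aldehyde only and leaves the methyl ketone alone, the new carbinol configuration being irrelevant.

**Step 6**
Reactants: 9 1-[(1S,2R)-1,2-dimethyl-2-(2-oxopropyl)cyclopentyl]prop-2-en-1-ol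
Product: 10 1-[(1S,2R)-1,2-dimethyl-2-(2-oxopropyl)cyclopentyl]prop-2-en-1-one
Conditions: Dess–Martin periodinane, CH2Cl2, 0 °C
Reagents that add atoms: none
Why: Dess–Martin oxidation of the allylic alcohol (open form of its hemiketal) gives the vinyl ketone needed as radical acceptor.

**Step 7 (key step)**
Reactants: 10 1-[(1S,2R)-1,2-dimethyl-2-(2-oxopropyl)cyclopentyl]prop-2-en-1-one, 11 propan-2-ol
Product: 14 (3aS,7aR)-5-(2-hydroxy-2-methylpropyl)-3a,6,7a-trimethyl-1,2,3,3a,7,7a-hexahydro-4H-inden-4-one, via hydroxy diketone 12 (not isolated), via aldol adduct 13 (not isolated)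
Conditions: (Bu4N)4W10O32 (2 mol%), 11/MeCN 1:1, 390 nm LED, rt, degassed; then KOH (0.3 equiv), MeOH, rt→40 °C
Reagents that add atoms: none
Why: Decatungstate hydrogen-atom transfer from 2-propanol gives the 2-hydroxyprop-2-yl (ketyl) radical, in which acetone's carbonyl carbon reacts as a nucleophile and adds to the electrophilic β-carbon of the vinyl ketone (Giese addition), and mild base then closes the 1,5-diketone by intramolecular aldol condensation (Robinson-type ring closure) at the unhindered methyl ketone without touching either quaternary centre.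

**Step 8**
Reactants: 14 (3aS,7aR)-5-(2-hydroxy-2-methylpropyl)-3a,6,7a-trimethyl-1,2,3,3a,7,7a-hexahydro-4H-inden-4-one, 15 but-3-en-2-one
Product: 16 (3aS,7aR)-6-(2-hydroxy-2-methylbut-3-en-1-yl)-5-(2-hydroxy-2-methylpropyl)-3a,7a-dimethyl-1,2,3,3a,7,7a-hexahydro-4H-inden-4-one (both carbinol epimers)
Conditions: LDA (2.2 equiv), THF, −78 °C; 15, −78 °C, 10 min; AcOH quench at −78 °C
Reagents that add atoms: none
Why: Kinetic γ-deprotonation at the exposed C6-methyl gives the cross-conjugated dienolate, whose fully substituted α-carbon forces attack on the carbonyl of methyl vinyl ketone through the γ-carbon at −78 °C (vinylogous aldol, 1,2-addition), and the new carbinol centre is erased in step 11.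

**Step 9**
Reactants: 17 4-methoxy-2-methylphenol
Product: 18 2-iodo-4-methoxy-6-methylphenol
Conditions: NIS (1.05 equiv), TsOH·H2O (10 mol%), MeCN, 0 °C
Reagents that add atoms: N-iodosuccinimide, O=C1CCC(=O)N1I
Why: Electrophilic aromatic iodination goes to the only free position ortho to the hydroxyl, the strongest donor.

**Step 10**
Reactants: 16 (3aS,7aR)-6-(2-hydroxy-2-methylbut-3-en-1-yl)-5-(2-hydroxy-2-methylpropyl)-3a,7a-dimethyl-1,2,3,3a,7,7a-hexahydro-4H-inden-4-one, 18 2-iodo-4-methoxy-6-methylphenol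
Product: 19 (3aS,7aR)-6-[(3E)-2-hydroxy-4-(2-hydroxy-5-methoxy-3-methylphenyl)-2-methylbut-3-en-1-yl]-5-(2-hydroxy-2-methylpropyl)-3a,7a-dimethyl-1,2,3,3a,7,7a-hexahydro-4H-inden-4-one (both carbinol epimers)
Conditions: Pd(OAc)2 (5 mol%), Bu4NCl, NaHCO3, DMF, 60 °C
Reagents that add atoms: none
Why: Mizoroki–Heck arylation of the terminal vinyl group under ligand-free phase-transfer conditions gives the E-styrene, β-hydride elimination being possible only towards the benzylic carbon.

**Step 11**
Reactants: 19 (3aS,7aR)-6-[(3E)-2-hydroxy-4-(2-hydroxy-5-methoxy-3-methylphenyl)-2-methylbut-3-en-1-yl]-5-(2-hydroxy-2-methylpropyl)-3a,7a-dimethyl-1,2,3,3a,7,7a-hexahydro-4H-inden-4-one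
Product: 20 (3aS,7aR)-5-(2-hydroxy-2-methylpropyl)-6-{[(2S)-6-methoxy-2,8-dimethyl-2H-chromen-2-yl]methyl}-3a,7a-dimethyl-1,2,3,3a,7,7a-hexahydro-4H-inden-4-one
Conditions: BINOL-derived chiral N-triflylphosphoramide (10 mol%), 4 Å MS, toluene, −78→−40 °C
Reagents that add atoms: none
Why: The chiral acid ionises only the styryl-conjugated tertiary allylic alcohol to a contact ion pair (protonated vinylogous o-quinone methide, free to turn from E to the cisoid form), and closure by the phenol oxygen inside the chiral anion's pocket (Brønsted-acid-catalysed asymmetric allylic substitution) sets C2 as S while the saturated tertiary alcohol and the enone stay inert.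

**Compound list**
1 | pentane-2,4-dione | CC(=O)CC(C)=O | starting material
2 | (E)-4-oxopent-2-en-2-yl trifluoromethanesulfonate | C/C(OS(=O)(=O)C(F)(F)F)=C\C(C)=O | intermediate
3 | 2-methylpent-4-en-1-ol (racemic) | C=CCC(C)CO | starting material
4 | 9-{4-methyl-5-[(9-borabicyclo[3.3.1]nonan-9-yl)oxy]pentyl}-9-borabicyclo[3.3.1]nonane | CC(COB1C2CCCC1CCC2)CCCB1C2CCCC1CCC2 | intermediate
5 | (3E)-9-hydroxy-4,8-dimethylnon-3-en-2-one (racemic) | OCC(C)CCC/C(C)=C/C(C)=O | intermediate
6 | (6E)-2,6-dimethyl-8-oxonon-6-enal (racemic) | O=CC(C)CCC/C(C)=C/C(C)=O | intermediate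
7 | (1S,2R)-1,2-dimethyl-2-(2-oxopropyl)cyclopentane-1-carbaldehyde (formyl and oxopropyl arms trans) | O=C[C@@]1(C)CCC[C@]1(C)CC(C)=O | intermediate
8 | vinyl bromide | C=CBr | starting material
9 | 1-[(1S,2R)-1,2-dimethyl-2-(2-oxopropyl)cyclopentyl]prop-2-en-1-ol (carbinol epimers) | C=CC(O)[C@@]1(C)CCC[C@]1(C)CC(C)=O | intermediate
10 | 1-[(1S,2R)-1,2-dimethyl-2-(2-oxopropyl)cyclopentyl]prop-2-en-1-one | C=CC(=O)[C@@]1(C)CCC[C@]1(C)CC(C)=O | intermediate
11 | propan-2-ol | CC(C)O | starting material
12 | 1-[(1S,2R)-1,2-dimethyl-2-(2-oxopropyl)cyclopentyl]-4-hydroxy-4-methylpentan-1-one | CC(C)(O)CCC(=O)[C@@]1(C)CCC[C@]1(C)CC(C)=O | intermediate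
13 | (3aS,7aR)-6-hydroxy-5-(2-hydroxy-2-methylpropyl)-3a,6,7a-trimethyloctahydro-4H-inden-4-one (C5/C6 epimers) | CC1(O)C(CC(C)(C)O)C(=O)[C@@]2(C)CCC[C@]2(C)C1 | intermediate
14 | (3aS,7aR)-5-(2-hydroxy-2-methylpropyl)-3a,6,7a-trimethyl-1,2,3,3a,7,7a-hexahydro-4H-inden-4-one | CC1=C(CC(C)(C)O)C(=O)[C@@]2(C)CCC[C@]2(C)C1 | intermediate
15 | but-3-en-2-one (methyl vinyl ketone) | C=CC(C)=O | starting material
16 | (3aS,7aR)-6-(2-hydroxy-2-methylbut-3-en-1-yl)-5-(2-hydroxy-2-methylpropyl)-3a,7a-dimethyl-1,2,3,3a,7,7a-hexahydro-4H-inden-4-one (carbinol epimers) | C=CC(C)(O)CC1=C(CC(C)(C)O)C(=O)[C@@]2(C)CCC[C@]2(C)C1 | intermediate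
17 | 4-methoxy-2-methylphenol | COc1ccc(O)c(C)c1 | starting material
18 | 2-iodo-4-methoxy-6-methylphenol | COc1cc(C)c(O)c(I)c1 | intermediate
19 | (3aS,7aR)-6-[(3E)-2-hydroxy-4-(2-hydroxy-5-methoxy-3-methylphenyl)-2-methylbut-3-en-1-yl]-5-(2-hydroxy-2-methylpropyl)-3a,7a-dimethyl-1,2,3,3a,7,7a-hexahydro-4H-inden-4-one (carbinol epimers) | COc1cc(C)c(O)c(/C=C/C(C)(O)CC2=C(CC(C)(C)O)C(=O)[C@@]3(C)CCC[C@]3(C)C2)c1 | intermediate
20 | (3aS,7aR)-5-(2-hydroxy-2-methylpropyl)-6-{[(2S)-6-methoxy-2,8-dimethyl-2H-chromen-2-yl]methyl}-3a,7a-dimethyl-1,2,3,3a,7,7a-hexahydro-4H-inden-4-one | COc1cc(C)c2c(c1)C=C[C@](C)(CC1=C(CC(C)(C)O)C(=O)[C@@]3(C)CCC[C@]3(C)C1)O2 | target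

**Step count**
Total: 11 steps. Longest linear sequence: 10 steps (steps 1–8, 10, 11); step 9 is a one-step side branch.

**Three steps most likely to fail**

Step 4 (two adjacent quaternary carbons from an enamine; enantioselectivity, and possible onward aldol of 7). The fallback sets out from 6 and comes back at 7, replacing catalysis by a stoichiometric chiral imine. Compound 6 is condensed with one enantiomer of 1-phenylethylamine to (3E)-4,8-dimethyl-9-[(1-phenylethyl)imino]non-3-en-2-one F1. Warming F1 in toluene lets its secondary-enamine tautomer add to the enone in a neutral, intramolecular aza-ene-type Michael reaction, giving 1-[(1R,2S)-1,2-dimethyl-2-{[(1-phenylethyl)imino]methyl}cyclopentyl]propan-2-one F2. Aqueous acetic acid hydrolyses F2 to 7 and returns the amine. The relative and absolute outcome would have to be confirmed, and the amine antipode chosen accordingly.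

Step 8 (α versus γ attack, 1,2 versus 1,4 addition to methyl vinyl ketone). The fallback sets out from 14 and comes back at 16, using a Lewis-acid vinylogous Mukaiyama aldol with an aldehyde and building the tertiary carbinol afterwards. Kinetic bis-silylation (LDA, Me3SiCl) gives trimethyl{[(3aS,7aR)-3a,7a-dimethyl-6-methylidene-5-{2-methyl-2-[(trimethylsilyl)oxy]propyl}-2,3,3a,6,7,7a-hexahydro-1H-inden-4-yl]oxy}silane F3. Reaction with acetaldehyde and BF3·OEt2 at −78 °C (γ-selective), followed by a desilylating work-up, gives (3aS,7aR)-6-(2-hydroxypropyl)-5-(2-hydroxy-2-methylpropyl)-3a,7a-dimethyl-1,2,3,3a,7,7a-hexahydro-4H-inden-4-one F4. Dess–Martin oxidation gives (3aS,7aR)-5-(2-hydroxy-2-methylpropyl)-3a,7a-dimethyl-6-(2-oxopropyl)-1,2,3,3a,7,7a-hexahydro-4H-inden-4-one F5. Vinylmagnesium bromide with CeCl3 then adds to the unhindered methyl ketone to give 16. This fallback still relies on the same kinetic deprotonation at the C6-methyl.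

Step 11 (the chiral acid must tell methyl from CH2R at C2; precedent is for aryl/alkyl pairs). The fallback sets out from 19 and comes back at 20, giving up catalyst control for separation and recycling. Cyclisation with an achiral acid (PPTS, CH2Cl2, 0 °C) gives 20 together with its C2 epimer (3aS,7aR)-5-(2-hydroxy-2-methylpropyl)-6-{[(2R)-6-methoxy-2,8-dimethyl-2H-chromen-2-yl]methyl}-3a,7a-dimethyl-1,2,3,3a,7,7a-hexahydro-4H-inden-4-one F6. The two are diastereomers and are separated by chromatography. F6 is re-equilibrated at C2 alone by 365 nm irradiation (electrocyclic opening and re-closure of the 2H-chromene) and separated again.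

**Further compounds**
F1 | step 4 | (3E)-4,8-dimethyl-9-[(1-phenylethyl)imino]non-3-en-2-one (phenylethyl stereochemistry not shown here or in F2) | CC(N=CC(C)CCC/C(C)=C/C(C)=O)c1ccccc1
F2 | step 4 | 1-[(1R,2S)-1,2-dimethyl-2-{[(1-phenylethyl)imino]methyl}cyclopentyl]propan-2-one | CC(N=C[C@@]1(C)CCC[C@]1(C)CC(C)=O)c1ccccc1
F3 | step 8 | trimethyl{[(3aS,7aR)-3a,7a-dimethyl-6-methylidene-5-{2-methyl-2-[(trimethylsilyl)oxy]propyl}-2,3,3a,6,7,7a-hexahydro-1H-inden-4-yl]oxy}silane | C=C1C(CC(C)(C)O[Si](C)(C)C)=C(O[Si](C)(C)C)[C@@]2(C)CCC[C@]2(C)C1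
F4 | step 8 | (3aS,7aR)-6-(2-hydroxypropyl)-5-(2-hydroxy-2-methylpropyl)-3a,7a-dimethyl-1,2,3,3a,7,7a-hexahydro-4H-inden-4-one (carbinol epimers) | CC(O)CC1=C(CC(C)(C)O)C(=O)[C@@]2(C)CCC[C@]2(C)C1
F5 | step 8 | (3aS,7aR)-5-(2-hydroxy-2-methylpropyl)-3a,7a-dimethyl-6-(2-oxopropyl)-1,2,3,3a,7,7a-hexahydro-4H-inden-4-one | CC(=O)CC1=C(CC(C)(C)O)C(=O)[C@@]2(C)CCC[C@]2(C)C1
F6 | step 11 | (3aS,7aR)-5-(2-hydroxy-2-methylpropyl)-6-{[(2R)-6-methoxy-2,8-dimethyl-2H-chromen-2-yl]methyl}-3a,7a-dimethyl-1,2,3,3a,7,7a-hexahydro-4H-inden-4-one | COc1cc(C)c2c(c1)C=C[C@@](C)(CC1=C(CC(C)(C)O)C(=O)[C@@]3(C)CCC[C@]3(C)C1)O2
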